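**Plan**

1. Ring numbering: C1 (OAc), C2=C3 (C7H2OBz on C3), C4 (OH), C5 (OBz), C6 (OH). The retrosynthesis cuts the three ester C–O bonds, then C3–C7 (back to a C3 ketone through a spiro-epoxide), then the ring bond C1–C2 (aldol retron: C1 carbinol β to the C3 carbonyl).
2. Enabling feature: C6, C5 and C4 carry the configuration of C2, C3 and C4 of L-rhamnose. The sugar's C6 methyl maps onto ring C2 once sugar C5 is a ketone, so the carbocycle is the internal aldol of a 6-deoxyhexos-5-ulose.
3. Forward: L-rhamnose → benzyl pyranoside, 2,3-acetonide, 4-O-TIPS → lactol → 1,5-diol → double Swern oxidation → keto-aldehyde → proline aldol, which closes the only carbocycle.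
4. Then C1–OTES, sulfur-ylide methylene transfer to C3 (brings C7), epoxide-to-allylic-alcohol isomerisation (C2=C3), C7 benzoate, C1 acetate.
5. End game: acetonide off, C5 benzoate by orthobenzoate opening of the cis-5,6-diol, TIPS off.
6. Stereochemistry: C4, C5 and C6 come from L-rhamnose; C1 is set in the aldol, trans to C6–O, through a chair-like transition state.

Key step: step 7

Remark (numbering): carbocycles carry the target's ring numbering; sugar-derived compounds keep sugar numbering. Sugar C1, C2, C3, C4, C5, C6 become ring C1, C6, C5, C4, C3, C2.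
Assumption: the spiro carbon of 12 and the orthoester carbon of 21 are transient stereocentres. 12 is drawn as the epimer expected from ylide attack anti to the two silyloxy groups, and 21 is a mixture at the orthoester carbon; neither affects later compounds.

**Route**

Step 1
Reactants: 1 L-rhamnose (as the monohydrate); 2 benzyl alcohol
Product: 3 benzyl α-L-rhamnopyranoside
Conditions: BnOH (solvent), TsOH·H2O (cat.), 80 °C
Reagents that add atoms: none
Why: Fischer glycosidation under thermodynamic control, in which the anomeric effect favours the axial α-pyranoside; this masks C1 and leaves the cis-2,3-diol and the 4-OH free.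

Step 2
Reactants: 3 benzyl α-L-rhamnopyranoside
Product: 4 benzyl 2,3-O-isopropylidene-α-L-rhamnopyranoside
Conditions: Me2C(OMe)2, TsOH·H2O (cat.), acetone, rt
Reagents that add atoms: 2,2-dimethoxypropane, COC(C)(C)OC
Why: Acid-catalysed transacetalisation; only the cis-2,3-diol can close a five-membered dioxolane, so the 4-OH stays free.

Step 3
Reactants: 4 benzyl 2,3-O-isopropylidene-α-L-rhamnopyranoside
Product: 5 benzyl 2,3-O-isopropylidene-4-O-(triisopropylsilyl)-α-L-rhamnopyranoside
Conditions: TIPSOTf, 2,6-lutidine, CH2Cl2, 0 °C → rt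
Reagents that add atoms: triisopropylsilyl trifluoromethanesulfonate, CC(C)[Si](C(C)C)(C(C)C)OS(=O)(=O)C(F)(F)F
Why: Silylation of the hindered secondary hydroxyl with a silyl triflate and a hindered pyridine base; the bulky TIPS group is chosen because it should not migrate to the neighbouring C5 oxygen in step 5 and should outlast the acid of step 14.

Step 4
Reactants: 5 benzyl 2,3-O-isopropylidene-4-O-(triisopropylsilyl)-α-L-rhamnopyranoside
Product: 6 2,3-O-isopropylidene-4-O-(triisopropylsilyl)-L-rhamnopyranose (anomeric mixture)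
Conditions: H2 (1 atm), 10% Pd/C, EtOAc, rt
Reagents that add atoms: none
Why: Catalytic hydrogenolysis of the anomeric benzyl ether frees the lactol, while the acetonide and the silyl ether are inert under neutral conditions.

Step 5
Reactants: 6 2,3-O-isopropylidene-4-O-(triisopropylsilyl)-L-rhamnopyranose
Product: 7 6-deoxy-2,3-O-isopropylidene-4-O-(triisopropylsilyl)-L-mannitol (sugar numbering kept: C1 is CH2OH and C5 is CHOH)
Conditions: NaBH4, EtOH, 0 °C
Reagents that add atoms: none
Why: Borohydride reduction of the aldehyde form in equilibrium with the lactol gives the 1,5-diol and exposes the sugar C5 hydroxyl for oxidation; no stereocentre is touched.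

Step 6
Reactants: 7 6-deoxy-2,3-O-isopropylidene-4-O-(triisopropylsilyl)-L-mannitol
Product: 8 6-deoxy-2,3-O-isopropylidene-4-O-(triisopropylsilyl)-L-lyxo-hexos-5-ulose (used crude)
Conditions: (COCl)2, DMSO, CH2Cl2, −78 °C; iPr2NEt, −78 → −20 °C
Reagents that add atoms: none
Why: Swern oxidation turns both hydroxyls into alkoxysulfonium ions before the amine is added, so aldehyde and ketone appear together and the hydroxy-aldehyde cannot close to a lactol and over-oxidise to a lactone; the low temperature and hindered amine protect the α-oxygenated centres.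

Step 7
Reactants: 8 6-deoxy-2,3-O-isopropylidene-4-O-(triisopropylsilyl)-L-lyxo-hexos-5-ulose
Product: 9 (1R,4R,5S,6S)-1-hydroxy-5,6-(isopropylidenedioxy)-4-(triisopropylsilyloxy)cyclohexan-3-one
Conditions: proline (30 mol %, the enantiomer matched to 8), DMSO, rt
Reagents that add atoms: none
Why: Proline condenses with the methyl ketone to the terminal enamine (sugar C5=C6), whose CH2 adds to the aldehyde carbon (sugar C1) while the carboxylic acid protonates the aldehyde oxygen, and hydrolysis of the iminium returns the catalyst; this is an amine-catalysed intramolecular aldol of the Hajos–Parrish type and the ring-forming event of a Ferrier carbocyclisation. The single ring closes in a 6-(enolendo)-exo-trig mode, because both enamine carbons end up inside the cyclohexanone. The new C1 carbinol is set by the substrate: in the chair-like transition state C4–OTIPS and C5–O sit equatorial, C6–O axial and the acid-bound aldehyde oxygen axial beside nitrogen, so that oxygen lies anti to C6–O and avoids a 1,3-diaxial contact with C5–O, giving the 1,6-trans ketol; the proline enantiomer that favours the same carbinol sense is chosen by trial. Regioselectivity is needed and is secured because an enamine on the C4 side could only close a four-membered ring. Chemoselectivity (no dehydration, no β-loss of the C5 oxygen, no epimerisation at C4 or C6) rests on the nearly neutral medium and on the dioxolane, which holds the β C–O bonds out of alignment with the enamine and enol π systems; the reaction is stopped at full conversion so that retro-aldol equilibration cannot erode the kinetic outcome.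

Step 8
Reactants: 9 (1R,4R,5S,6S)-1-hydroxy-5,6-(isopropylidenedioxy)-4-(triisopropylsilyloxy)cyclohexan-3-one
Product: 10 (1R,4R,5S,6R)-5,6-(isopropylidenedioxy)-1-(triethylsilyloxy)-4-(triisopropylsilyloxy)cyclohexan-3-one
Conditions: TESCl, imidazole, DMF, 0 °C
Reagents that add atoms: chlorotriethylsilane, CC[Si](Cl)(CC)CC
Why: Silylation of the secondary carbinol with a chlorosilane and imidazole blocks retro-aldol and dehydration before basic reagents are used; a triethylsilyl ether is chosen so that it can later be removed beside the TIPS ether.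

Step 9
Reactants: 10 (1R,4R,5S,6R)-5,6-(isopropylidenedioxy)-1-(triethylsilyloxy)-4-(triisopropylsilyloxy)cyclohexan-3-one; 11 trimethylsulfonium iodide
Product: 12 (1R,3R,4R,5S,6R)-3,7-epoxy-5,6-(isopropylidenedioxy)-3-methyl-1-(triethylsilyloxy)-4-(triisopropylsilyloxy)cyclohexane (C7 is the oxirane CH2; oxirane oxygen cis to C4–O)
Conditions: Me3S+ I−, n-BuLi, THF, −10 → 0 °C
Reagents that add atoms: none
Why: Corey–Chaykovsky epoxidation, in which the unstabilised sulfur ylide adds irreversibly to the ketone and the betaine closes to the oxirane, bringing in C7; attack is expected anti to the C4 and C1 silyloxy groups, but the spiro centre is erased in step 10, so either epimer serves.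

Step 10
Reactants: 12 (1R,3R,4R,5S,6R)-3,7-epoxy-5,6-(isopropylidenedioxy)-3-methyl-1-(triethylsilyloxy)-4-(triisopropylsilyloxy)cyclohexane
Product: 13 (1R,4S,5S,6R)-3-(hydroxymethyl)-5,6-(isopropylidenedioxy)-1-(triethylsilyloxy)-4-(triisopropylsilyloxy)cyclohex-2-ene
Conditions: lithium 2,2,6,6-tetramethylpiperidide, Et2AlCl, toluene, 0 °C (aluminium amide formed first, then 12 added)
Reagents that add atoms: none
Why: Isomerisation of an epoxide to an allylic alcohol by an aluminium amide, a syn-elimination through a cyclic transition state in which aluminium holds the oxirane oxygen; the amide should take the accessible C2 methylene proton and not the hindered C4 methine (anti to the oxirane oxygen in the drawn epimer), giving the C2=C3 alkene and the C7 alcohol.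

Step 11
Reactants: 13 (1R,4S,5S,6R)-3-(hydroxymethyl)-5,6-(isopropylidenedioxy)-1-(triethylsilyloxy)-4-(triisopropylsilyloxy)cyclohex-2-ene; 14 benzoyl chloride
Product: 15 (1R,4S,5S,6R)-3-(benzoyloxymethyl)-5,6-(isopropylidenedioxy)-1-(triethylsilyloxy)-4-(triisopropylsilyloxy)cyclohex-2-ene
Conditions: BzCl, pyridine, DMAP (cat.), CH2Cl2, 0 °C
Reagents that add atoms: none
Why: Acylation of the only free hydroxyl (primary, allylic) with an acid chloride under nucleophilic catalysis.

Step 12
Reactants: 15 (1R,4S,5S,6R)-3-(benzoyloxymethyl)-5,6-(isopropylidenedioxy)-1-(triethylsilyloxy)-4-(triisopropylsilyloxy)cyclohex-2-ene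
Product: 16 (1R,4S,5S,6S)-3-(benzoyloxymethyl)-5,6-(isopropylidenedioxy)-4-(triisopropylsilyloxy)cyclohex-2-en-1-ol
Conditions: HF·pyridine, pyridine, THF, 0 °C
Reagents that add atoms: none
Why: Buffered fluoride desilylation is far faster for a triethylsilyl than for a triisopropylsilyl ether, and the acetonide and the benzoate are inert to it.

Step 13
Reactants: 16 (1R,4S,5S,6S)-3-(benzoyloxymethyl)-5,6-(isopropylidenedioxy)-4-(triisopropylsilyloxy)cyclohex-2-en-1-ol; 17 acetic anhydride
Product: 18 (1R,4S,5S,6S)-1-acetoxy-3-(benzoyloxymethyl)-5,6-(isopropylidenedioxy)-4-(triisopropylsilyloxy)cyclohex-2-ene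
Conditions: Ac2O, pyridine, DMAP (cat.), CH2Cl2, 0 °C → rt
Reagents that add atoms: none
Why: DMAP-catalysed acetylation of the allylic secondary alcohol; the C–O bond at C1 is not broken, so its configuration is kept.

Step 14
Reactants: 18 (1R,4S,5S,6S)-1-acetoxy-3-(benzoyloxymethyl)-5,6-(isopropylidenedioxy)-4-(triisopropylsilyloxy)cyclohex-2-ene
Product: 19 (1R,4S,5S,6R)-1-acetoxy-3-(benzoyloxymethyl)-4-(triisopropylsilyloxy)cyclohex-2-ene-5,6-diol
Conditions: TFA–H2O (9:1), CH2Cl2, 0 °C
Reagents that add atoms: none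
Why: Acid hydrolysis of the dioxolane; the TIPS ether and the three esters should survive short exposure to aqueous trifluoroacetic acid at 0 °C.

Step 15
Reactants: 19 (1R,4S,5S,6R)-1-acetoxy-3-(benzoyloxymethyl)-4-(triisopropylsilyloxy)cyclohex-2-ene-5,6-diol; 20 trimethyl orthobenzoate
Product: 22 (1R,4S,5S,6S)-1-acetoxy-5-benzoyloxy-3-(benzoyloxymethyl)-4-(triisopropylsilyloxy)cyclohex-2-en-6-ol, via cyclic methyl orthobenzoate 21 (not isolated)
Conditions: PhC(OMe)3, CSA (cat.), MeCN, rt; then 80% aq. AcOH, 0 °C → rt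
Reagents that add atoms: water, O
Why: Orthoester exchange on the cis-5,6-diol followed by mild acid hydrolysis through the dioxolanylium ion, whose hemiorthoester collapses to the ester on the axial oxygen; with the bulky C4–OTIPS pseudo-axial (avoiding allylic strain with C7) the half-chair has C5–O axial and C6–O equatorial, so the benzoate should land on C5.

Step 16
Reactants: 22 (1R,4S,5S,6S)-1-acetoxy-5-benzoyloxy-3-(benzoyloxymethyl)-4-(triisopropylsilyloxy)cyclohex-2-en-6-ol
Product: 23 (1R,4S,5R,6S)-1-acetoxy-5-benzoyloxy-3-(benzoyloxymethyl)cyclohex-2-ene-4,6-diol (CNP0169028.1)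
Conditions: HF·pyridine, THF, 0 °C → rt
Reagents that add atoms: none
Why: Acidic fluoride desilylation removes the last silyl ether without base, so the 1,2-acyl migrations that the free C4 and C6 hydroxyls would allow under basic fluoride are avoided.

**Compound list**

1 | L-rhamnose (6-deoxy-L-mannose) | O=C[C@H](O)[C@H](O)[C@@H](O)[C@@H](O)C | starting material
2 | benzyl alcohol | OCc1ccccc1 | starting material
3 | benzyl α-L-rhamnopyranoside | c1ccccc1CO[C@H]2[C@H](O)[C@H](O)[C@@H](O)[C@H](C)O2 | intermediate
4 | benzyl 2,3-O-isopropylidene-α-L-rhamnopyranoside | c1ccccc1CO[C@H]2[C@H](OC3(C)C)[C@H](O3)[C@@H](O)[C@H](C)O2 | intermediate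
5 | benzyl 2,3-O-isopropylidene-4-O-(triisopropylsilyl)-α-L-rhamnopyranoside | c1ccccc1CO[C@H]2[C@H](OC3(C)C)[C@H](O3)[C@@H](O[Si](C(C)C)(C(C)C)C(C)C)[C@H](C)O2 | intermediate
6 | 2,3-O-isopropylidene-4-O-(triisopropylsilyl)-L-rhamnopyranose (anomeric mixture) | OC1[C@H](OC2(C)C)[C@H](O2)[C@@H](O[Si](C(C)C)(C(C)C)C(C)C)[C@H](C)O1 | intermediate
7 | 6-deoxy-2,3-O-isopropylidene-4-O-(triisopropylsilyl)-L-mannitol | OC[C@H](OC1(C)C)[C@H](O1)[C@@H](O[Si](C(C)C)(C(C)C)C(C)C)[C@@H](O)C | intermediate
8 | 6-deoxy-2,3-O-isopropylidene-4-O-(triisopropylsilyl)-L-lyxo-hexos-5-ulose | O=C[C@H](OC1(C)C)[C@H](O1)[C@@H](O[Si](C(C)C)(C(C)C)C(C)C)C(C)=O | intermediate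
9 | (1R,4R,5S,6S)-1-hydroxy-5,6-(isopropylidenedioxy)-4-(triisopropylsilyloxy)cyclohexan-3-one | O[C@@H]1CC(=O)[C@H](O[Si](C(C)C)(C(C)C)C(C)C)[C@H]2OC(C)(C)O[C@@H]12 | intermediate
10 | (1R,4R,5S,6R)-5,6-(isopropylidenedioxy)-1-(triethylsilyloxy)-4-(triisopropylsilyloxy)cyclohexan-3-one | CC[Si](CC)(CC)O[C@@H]1CC(=O)[C@H](O[Si](C(C)C)(C(C)C)C(C)C)[C@H]2OC(C)(C)O[C@@H]12 | intermediate
11 | trimethylsulfonium iodide | C[S+](C)C.[I-] | starting material
12 | (1R,3R,4R,5S,6R)-3,7-epoxy-5,6-(isopropylidenedioxy)-3-methyl-1-(triethylsilyloxy)-4-(triisopropylsilyloxy)cyclohexane | CC[Si](CC)(CC)O[C@@H]1C[C@@]3(CO3)[C@H](O[Si](C(C)C)(C(C)C)C(C)C)[C@H]2OC(C)(C)O[C@@H]12 | intermediate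
13 | (1R,4S,5S,6R)-3-(hydroxymethyl)-5,6-(isopropylidenedioxy)-1-(triethylsilyloxy)-4-(triisopropylsilyloxy)cyclohex-2-ene | CC[Si](CC)(CC)O[C@@H]1C=C(CO)[C@H](O[Si](C(C)C)(C(C)C)C(C)C)[C@@H](OC2(C)C)[C@H]1O2 | intermediate
14 | benzoyl chloride | O=C(Cl)c1ccccc1 | starting material
15 | (1R,4S,5S,6R)-3-(benzoyloxymethyl)-5,6-(isopropylidenedioxy)-1-(triethylsilyloxy)-4-(triisopropylsilyloxy)cyclohex-2-ene | CC[Si](CC)(CC)O[C@@H]1C=C(COC(=O)c2ccccc2)[C@H](O[Si](C(C)C)(C(C)C)C(C)C)[C@@H](OC3(C)C)[C@H]1O3 | intermediate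
16 | (1R,4S,5S,6S)-3-(benzoyloxymethyl)-5,6-(isopropylidenedioxy)-4-(triisopropylsilyloxy)cyclohex-2-en-1-ol | O[C@@H]1C=C(COC(=O)c2ccccc2)[C@H](O[Si](C(C)C)(C(C)C)C(C)C)[C@@H](OC3(C)C)[C@H]1O3 | intermediate
17 | acetic anhydride | CC(=O)OC(C)=O | starting material
18 | (1R,4S,5S,6S)-1-acetoxy-3-(benzoyloxymethyl)-5,6-(isopropylidenedioxy)-4-(triisopropylsilyloxy)cyclohex-2-ene | CC(=O)O[C@@H]1C=C(COC(=O)c2ccccc2)[C@H](O[Si](C(C)C)(C(C)C)C(C)C)[C@@H](OC3(C)C)[C@H]1O3 | intermediate
19 | (1R,4S,5S,6R)-1-acetoxy-3-(benzoyloxymethyl)-4-(triisopropylsilyloxy)cyclohex-2-ene-5,6-diol | CC(=O)O[C@@H]1C=C(COC(=O)c2ccccc2)[C@H](O[Si](C(C)C)(C(C)C)C(C)C)[C@@H](O)[C@H]1O | intermediate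
20 | trimethyl orthobenzoate | COC(OC)(OC)c1ccccc1 | starting material
21 | 5,6-O-(α-methoxybenzylidene) orthoester of 19 (both epimers at the orthoester carbon) | CC(=O)O[C@@H]1C=C(COC(=O)c2ccccc2)[C@H](O[Si](C(C)C)(C(C)C)C(C)C)[C@@H](OC3(OC)c4ccccc4)[C@H]1O3 | intermediate
22 | (1R,4S,5S,6S)-1-acetoxy-5-benzoyloxy-3-(benzoyloxymethyl)-4-(triisopropylsilyloxy)cyclohex-2-en-6-ol | CC(=O)O[C@@H]1C=C(COC(=O)c2ccccc2)[C@H](O[Si](C(C)C)(C(C)C)C(C)C)[C@@H](OC(=O)c2ccccc2)[C@H]1O | intermediate
23 | (1R,4S,5R,6S)-1-acetoxy-5-benzoyloxy-3-(benzoyloxymethyl)cyclohex-2-ene-4,6-diol (CNP0169028.1) | CC(=O)O[C@@H]1C=C(COC(=O)c2ccccc2)[C@H](O)[C@@H](OC(=O)c2ccccc2)[C@H]1O | target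

**Step count and risks**

Total step count: 16. Longest linear sequence: 16 steps (1 → 23).

Steps most likely to fail:

Step 7 (aldol ring closure). The enamine may add to the wrong face of the aldehyde, or the hindered ketone may condense so slowly that an enamine on the aldehyde side epimerises C6 or expels the C5 oxygen. Fallback: set C1 by substitution instead of by the aldol. Setting out from 8, the cyclisation is run under equilibrating conditions (Et3N, CH2Cl2, rt), where the carbinol that is equatorial and cis to C6–O is expected to prevail, giving the C1-epimeric ketol F1. This is carried through the operations of steps 8–12: silylation to the triethylsilyl ether F2, ylide epoxidation to the spiro-epoxide F3, aluminium amide isomerisation to the allylic alcohol F4, benzoylation to the C7 benzoate F5 and buffered HF·pyridine to the C1-epimeric alcohol F6. A Mitsunobu reaction of F6 with acetic acid (PPh3, diisopropyl azodicarboxylate, AcOH, THF, 0 °C) then inverts C1 and installs the acetate in one operation, and the route is rejoined at 18.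

Step 15 (orthobenzoate opening). If the half-chair with C5–O equatorial is populated, the ring opening places the benzoate on C6, and acid-catalysed drift of the benzoyl group between the cis oxygens would blur the result further. Fallback: kinetic acylation of the equatorial oxygen through tin. Setting out from 19, Bu2SnO (toluene, reflux, azeotropic removal of water) gives the 5,6-O-dibutylstannylene acetal F7, which is treated with BzCl at 0 °C; stannylene acetals of cis-diols acylate the equatorial oxygen, so this is the complementary method for the case in which C5–O is equatorial. The route is rejoined at 22.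

Step 10 (epoxide isomerisation). The aluminium centre may act as a Lewis acid and trigger a hydride shift of the oxirane to the C7 aldehyde, or the amide may remove the C4 proton; enolisation during the preceding ylide step would compound the loss. Fallback: cross-coupling instead of epoxide chemistry. Setting out from 10, kinetic deprotonation at C2 and O-sulfonylation (KN(SiMe3)2, PhNTf2, THF, −78 °C) gives the C2-enol triflate F8. Stille coupling with (tributylstannyl)methanol (Pd(PPh3)4, a zerovalent palladium complex, LiCl, dioxane, 90 °C) then attaches C7 as the hydroxymethyl group, and the route is rejoined at 13.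

**Further compounds**

F1 | step 7 | C1-epimeric ketol (1-epi-9) | O[C@H]1CC(=O)[C@H](O[Si](C(C)C)(C(C)C)C(C)C)[C@H]2OC(C)(C)O[C@@H]12
F2 | step 7 | triethylsilyl ether of F1 (1-epi-10) | CC[Si](CC)(CC)O[C@H]1CC(=O)[C@H](O[Si](C(C)C)(C(C)C)C(C)C)[C@H]2OC(C)(C)O[C@@H]12
F3 | step 7 | spiro-epoxide from F2 (1-epi-12, one epimer at the spiro carbon drawn) | CC[Si](CC)(CC)O[C@H]1C[C@@]3(CO3)[C@H](O[Si](C(C)C)(C(C)C)C(C)C)[C@H]2OC(C)(C)O[C@@H]12
F4 | step 7 | allylic alcohol from F3 (1-epi-13) | CC[Si](CC)(CC)O[C@H]1C=C(CO)[C@H](O[Si](C(C)C)(C(C)C)C(C)C)[C@@H](OC2(C)C)[C@H]1O2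
F5 | step 7 | C7 benzoate of F4 (1-epi-15) | CC[Si](CC)(CC)O[C@H]1C=C(COC(=O)c2ccccc2)[C@H](O[Si](C(C)C)(C(C)C)C(C)C)[C@@H](OC3(C)C)[C@H]1O3
F6 | step 7 | C1-epimeric alcohol (1-epi-16) | O[C@H]1C=C(COC(=O)c2ccccc2)[C@H](O[Si](C(C)C)(C(C)C)C(C)C)[C@@H](OC3(C)C)[C@H]1O3
F7 | step 15 | 5,6-O-dibutylstannylene acetal of 19 | CC(=O)O[C@@H]1C=C(COC(=O)c2ccccc2)[C@H](O[Si](C(C)C)(C(C)C)C(C)C)[C@@H](O[Sn]3(CCCC)CCCC)[C@H]1O3
F8 | step 10 | C2-enol triflate of 10 (OTf on C3, C2=C3) | CC[Si](CC)(CC)O[C@@H]1C=C(OS(=O)(=O)C(F)(F)F)[C@H](O[Si](C(C)C)(C(C)C)C(C)C)[C@@H](OC2(C)C)[C@H]1O2
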